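## Analysis of the target

Gericudranin E (16) is a dihydroflavonol, a 3-hydroxychroman-4-one. Ring A (C4a to C8a) is a phloroglucinol unit with hydroxyls at C5 and C7 and a 4-hydroxybenzyl group on C6; ring C (O1, C2, C3, C4) carries the 4-hydroxyphenyl ring B at C2 and a hydroxyl at C3. C2 and C3 are the only stereocentres, both R, with aryl and hydroxyl trans and equatorial. This is the more stable relative configuration, so only the absolute configuration at C2 needs an external source and C3 can be set relative to it. The sensitive part is the α-hydroxy ketone next to a benzylic ether: base and air dehydrogenate C2–C3 to the flavonol, the 4′-hydroxyl helps the C2–O1 bond to open so that C2 epimerises, and five free hydroxyls sit on oxidisable rings. The real difficulty is ring A. In a phloroglucinol series the carbons that become C6 and C8 are alike until one of the two oxygens flanking the acyl carbon is chosen as O1, so putting the benzyl group on C6 and not C8 means telling two very similar phenols apart. The strategy rests on removing O5 in thought: ring A is then a 4-benzylresorcinol with one carbon ortho to one oxygen and para to the other (the future C4a) and one phenol next to it (the future O1), so the benzyl group falls on C6 by construction. In that 5-deoxy compound the C4 carbonyl has exactly one ortho C–H bond, C5–H, because the other ortho carbon, C8a, carries O1; the carbonyl can steer a metal to C5, and O5 is put in last.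

## Retrosynthetic reasoning

16 ⇒ 15. The four acyl–oxygen bonds at O3, O7, O4′ and the benzyl-ring oxygen are cut. The last step should only unmask, and it must do so without base, so that ring C neither opens nor is oxidised.

15 ⇒ 13. The C5–O bond is cut. This is the one oxygen whose absence makes ring A regiochemically unambiguous and which can be returned by chelation, since the C4 carbonyl of tetraacetate 13 sits peri to C5–H. The forward reaction must oxygenate one of ten aryl C–H bonds and leave C2, C3 and the diarylmethane CH2 alone. Acetates are chosen because they lower the electron density of all three arenes.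

13 ⇒ 12 ⇒ 11. Four O–acetyl bonds, then three O–benzyl bonds, are cut. Benzyl ethers suit the alkylation, condensation and enol ether chemistry of the early steps, but they are electron-rich and would not survive a hypervalent iodine oxidant. The exchange costs two simple steps: hydrogenolysis of 11 to tetraol 12 and peracetylation.

11 ⇒ 9 ⇒ 8. The C3–O bond is cut. C3 is α to the ketone of flavanone 8, so its silyl enol ether 9 can take up electrophilic oxygen. The C2 aryl group shields one face, and the trans product is also the thermodynamic one, so C3 follows from C2.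

8 ⇒ 6 + 7. The C2–C1′ bond is cut. This is the only bond whose formation creates a stereocentre under catalyst control, and cutting it makes the route convergent: ring B arrives as boronic acid 7 and adds to the C2=C3 bond of chromone 6 enantioselectively.

6 ⇒ 4 (through 5). The O1–C2 and C2–C3 bonds are cut. C2 is a single carbon at the formic acid oxidation level that condenses with the methyl ketone of 4 to enaminone 5, which closes onto the free ortho phenol. The forward step needs the other two phenols masked and the chelated one free, which is how 4 is built.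

4 ⇒ 3 ⇒ 2. Two O–benzyl bonds and then the C4–C4a acyl bond are cut. The chelated hydroxyl of 3 stays free on benzylation, so no selective protection has to be devised. The acetyl group can enter diarylmethane 2 at only one unhindered, doubly activated position. This is where the C6 benzyl regiochemistry of the target is fixed.

2 ⇒ 1. The benzylic C–H bonds are traced to the carbonyl of benzophenone 1. The diarylmethane skeleton is bought with the right connectivity, so no Friedel–Crafts benzylation with its ortho/para ambiguity is needed; the forward step is a deoxygenation.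

## Alternatives that were turned down

Alternative 1: ring expansion by α-ketol shift. The C2–C3 bond of the benzyl-protected flavanonol A1, (2R,3R)-5,7-bis(benzyloxy)-6-[4-(benzyloxy)benzyl]-2-[4-(benzyloxy)phenyl]-3-hydroxychroman-4-one, is cut. Its precursor is an isomer with a five-membered oxygen ring, in which C2 is bonded to the future C4, a tertiary carbinol that also bears the formyl carbon (the future C3).
- Forward key step: a chelating Lewis acid binds the hydroxyl and formyl oxygens, C2 shifts from the carbinol carbon to the formyl carbon, the carbinol becomes the C4 ketone and the formyl carbon becomes the C3 carbinol.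
- For: one isomerisation forms the C2–C3 bond, ring C and the C3 stereocentre. The migrating carbon keeps its configuration. All oxygens are present from the start, so the route ends with a single hydrogenolysis.
- Against: the rearrangement substrate is harder to make than A1. It needs a formyl anion equivalent added to a hindered ketone whose neighbouring C2 is benzylic, oxygenated and easily epimerised. The electron-rich aryl carbon can migrate instead of C2, which would give the isomeric 4-hydroxy-3-ketone. The shift is reversible and under thermodynamic control. The 6- versus 8-benzyl question on the phloroglucinol ring is not answered at all.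
- Comparison: this alternative is stronger on bond economy at the core, since one step does the work of steps 5 to 7 below, and it needs no late oxidation. The chosen route offers a precursor made only by standard reactions, a ring A that is unambiguous from compound 1 on, and an uncertain step that makes no skeletal bond.

Alternative 2: conjugate arylation of a chromone that already has O5. The C2–C1′ bond of A2, (2S)-5,7-bis(benzyloxy)-6-[4-(benzyloxy)benzyl]-2-[4-(benzyloxy)phenyl]chroman-4-one, is cut. This is the bond cut between 8 and 6 + 7 in the chosen route, but the acceptor differs from 6 by a benzyloxy group at C5.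
- Forward key step: an aryl–palladium species from boronic acid 7 and a divalent palladium trifluoroacetate with a chiral pyridine–oxazoline ligand adds across C2=C3.
- For: the reaction type is established and every ring A oxygen is in place. Only benzyl ethers are used, there is no C–H oxidation and no acetate stage. After hydroxylation at C3 one hydrogenolysis ends the synthesis. On reliability of the key step and on the end game this alternative is the stronger one.
- Against: the acceptor needs a C-benzylated phloroglucinol ketone in which the hydroxyl next to the benzyl group is protected and the less hindered chelated hydroxyl is left free for ring closure. Ordinary protection does the opposite and would lead to the 8-benzyl isomer. The extra C5 alkoxy group also makes the enone more electron-rich and crowds the carbonyl, both of which slow the insertion.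
- Comparison: the chosen route uses the same reaction on the less hindered, less electron-rich 6. It pays with a protecting-group exchange and a riskier oxidation, and removes the 6/8 problem at its root.

Alternative 3: sulfur-tethered delivery of the benzyl carbon. The C6–CH bond of A3, (2R,3R)-7-(benzyloxy)-2-[4-(benzyloxy)phenyl]-6-{[4-(benzyloxy)phenyl](phenylthio)methyl}-3-(tert-butyldimethylsilyloxy)-5-hydroxychroman-4-one (both epimers at the thioether carbon), is cut. The precursors are a flavanonol core with only O5 free and a benzylic phenyl sulfoxide.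
- Forward key step: the 5-hydroxyl attacks the anhydride-activated sulfoxide. The aryloxysulfonium salt is deprotonated at the benzylic carbon, and a [2,3]-sigmatropic shift carries that carbon to C6 while the O5–S bond breaks.
- For: the tether can reach only C6, because C4a is blocked, so the regiochemistry is solved with the natural oxygenation pattern. The route is convergent and joins two large fragments late.
- Against: the 5-hydroxyl is hydrogen-bonded to the C4 carbonyl and is the poorest nucleophile in the molecule. An activated benzylic sulfoxide can also ionise to a thionium ion (the ordinary Pummerer path), which would alkylate ring A at C8 as well as C6. The sulfur must afterwards be removed reductively without touching the benzyl ethers, the ketone or the C2–O1 bond, and the silyl ether must be cleaved.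
- Comparison: this alternative is stronger on convergence. The chosen route is linear, but it settles the regiochemistry by the choice of starting material and not by a delicate rearrangement, and its key step needs no clean-up steps.

Key step: step 10

Assumption: the (R)-configured tert-butyl pyridine–oxazoline ligand is taken to deliver the aryl group to the face of 6 that gives (2S)-8; if the sense of induction is the reverse, the (S)-ligand is used and nothing else changes.

## Route

Step 1
Reactants: 1 2,4,4′-trihydroxybenzophenone
Product: 2 4-(4-hydroxybenzyl)benzene-1,3-diol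
Conditions: Et3SiH (3 equiv), CF3CO2H, rt to 50 °C
Reagents that add atoms: none
Why: Ionic hydrogenation: the protonated diaryl ketone and then the donor-stabilised benzhydryl cation each accept hydride from the silane, so C=O becomes CH2 with the substitution pattern of both rings unchanged. Excess silane keeps the cation from alkylating a second resorcinol ring.

Step 2
Reactants: 2 4-(4-hydroxybenzyl)benzene-1,3-diol
Product: 3 1-[2,4-dihydroxy-5-(4-hydroxybenzyl)phenyl]ethan-1-one
Conditions: AcOH, BF3·OEt2, 90 °C; then aq. NaOAc
Reagents that add atoms: acetic acid, CC(=O)O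
Why: Friedel–Crafts (Nencki-type) C-acylation of a resorcinol. The acetyl group enters the one carbon that is ortho to one hydroxyl and para to the other; the carbon between the two hydroxyls is hindered and the para-substituted phenol ring is far less nucleophilic.

Step 3
Reactants: 3 1-[2,4-dihydroxy-5-(4-hydroxybenzyl)phenyl]ethan-1-one
Product: 4 1-{4-(benzyloxy)-5-[4-(benzyloxy)benzyl]-2-hydroxyphenyl}ethan-1-one
Conditions: BnBr (2.1 equiv), K2CO3, acetone, reflux
Reagents that add atoms: benzyl bromide, BrCc1ccccc1
Why: Williamson etherification. The hydroxyl ortho to the acetyl group is held in a hydrogen bond to the carbonyl and is not alkylated by a weak base and a limited amount of halide, so only the two free phenols are benzylated.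

Step 4
Reactants: 4 1-{4-(benzyloxy)-5-[4-(benzyloxy)benzyl]-2-hydroxyphenyl}ethan-1-one
Product: 6 7-(benzyloxy)-6-[4-(benzyloxy)benzyl]-4H-chromen-4-one, via enaminone 5 (not isolated)
Conditions: Me2NCH(OMe)2, toluene, 100 °C; then conc. HCl, CH2Cl2, 40 °C
Reagents that add atoms: N,N-dimethylformamide dimethyl acetal, COC(OC)N(C)C
Why: Condensation of the methyl ketone with the amide acetal gives the vinylogous amide 5. On acidification the ortho phenol adds to its β-carbon and dimethylamine is lost (addition–elimination), which closes the pyranone ring of the chromone.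

Step 5
Reactants: 6 7-(benzyloxy)-6-[4-(benzyloxy)benzyl]-4H-chromen-4-one; 7 4-(benzyloxy)phenylboronic acid
Product: 8 (2S)-7-(benzyloxy)-6-[4-(benzyloxy)benzyl]-2-[4-(benzyloxy)phenyl]chroman-4-one
Conditions: Pd(OCOCF3)2 (5 mol %), (R)-4-tert-butyl-2-(pyridin-2-yl)-4,5-dihydrooxazole (6 mol %), NH4PF6 (30 mol %), H2O (5 equiv), ClCH2CH2Cl, 60 °C
Reagents that add atoms: none
Why: Palladium-catalysed enantioselective conjugate addition of an arylboronic acid to a chromone: transmetalation gives a cationic aryl complex of divalent palladium, the aryl group inserts across C2=C3 and water protonates the palladium enolate. The tert-butyl group of the oxazoline blocks one face of the bound chromone during insertion, which should set C2 as S.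

Step 6
Reactants: 8 (2S)-7-(benzyloxy)-6-[4-(benzyloxy)benzyl]-2-[4-(benzyloxy)phenyl]chroman-4-one
Product: 9 (2S)-7-(benzyloxy)-6-[4-(benzyloxy)benzyl]-2-[4-(benzyloxy)phenyl]-4-(trimethylsilyloxy)-2H-chromene
Conditions: Me3SiOTf, Et3N, CH2Cl2, 0 °C; pentane, cold aq. NaHCO3 wash; used crude
Reagents that add atoms: trimethylsilyl trifluoromethanesulfonate, C[Si](C)(C)OS(=O)(=O)C(F)(F)F
Why: Soft enolisation: the silyl triflate activates the carbonyl and the amine removes a C3 proton. No free enolate is formed that could expel the phenoxide O1 and open ring C, so C2 keeps its configuration.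

Step 7
Reactants: 9 (2S)-7-(benzyloxy)-6-[4-(benzyloxy)benzyl]-2-[4-(benzyloxy)phenyl]-4-(trimethylsilyloxy)-2H-chromene
Product: 11 (2R,3R)-7-(benzyloxy)-6-[4-(benzyloxy)benzyl]-2-[4-(benzyloxy)phenyl]-3-hydroxychroman-4-one, via 3-silyloxy ketone 10 (not isolated)
Conditions: mCPBA, CH2Cl2, −20 °C; then 1 M HCl, THF, 0 °C
Reagents that add atoms: 3-chloroperbenzoic acid, OOC(=O)c1cccc(Cl)c1
Why: Rubottom oxidation: the peracid epoxidises the enol ether on the face anti to the C2 aryl group, the silyloxy epoxide opens with 1,4-silyl shift to 10, and dilute acid removes the silyl group. Oxygen therefore arrives trans to the aryl group, which is also the more stable arrangement, giving (2R,3R). The change of the C2 descriptor from S to R is only a change in substituent ranking.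

Step 8
Reactants: 11 (2R,3R)-7-(benzyloxy)-6-[4-(benzyloxy)benzyl]-2-[4-(benzyloxy)phenyl]-3-hydroxychroman-4-one
Product: 12 (2R,3R)-3,7-dihydroxy-6-(4-hydroxybenzyl)-2-(4-hydroxyphenyl)chroman-4-one
Conditions: H2 (1 atm), Pd/C (10 wt %), EtOAc/MeOH, rt
Reagents that add atoms: none
Why: Hydrogenolysis of three aryl benzyl ethers under neutral conditions. The donor-substituted aryl ketone and the C2–O1 bond react much more slowly, and the reaction is stopped after uptake of three equivalents of hydrogen.

Step 9
Reactants: 12 (2R,3R)-3,7-dihydroxy-6-(4-hydroxybenzyl)-2-(4-hydroxyphenyl)chroman-4-one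
Product: 13 (2R,3R)-6-(4-acetoxybenzyl)-2-(4-acetoxyphenyl)-4-oxochroman-3,7-diyl diacetate
Conditions: Ac2O, pyridine, 0 °C to rt
Reagents that add atoms: acetic anhydride, CC(=O)OC(C)=O
Why: Acylation of the three phenols and the secondary C3 hydroxyl. Pyridine is too weak a base to enolise C3 or open ring C, so both stereocentres are kept.

Step 10
Reactants: 13 (2R,3R)-6-(4-acetoxybenzyl)-2-(4-acetoxyphenyl)-4-oxochroman-3,7-diyl diacetate
Product: 15 (2R,3R)-6-(4-acetoxybenzyl)-2-(4-acetoxyphenyl)-5-hydroxy-4-oxochroman-3,7-diyl diacetate, via C5 trifluoroacetate 14 (not isolated)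
Conditions: Pd(OAc)2 (10 mol %), PhI(OCOCF3)2 (2 equiv), ClCH2CH2Cl, 80 °C; then H2O, THF, rt
Reagents that add atoms: [bis(trifluoroacetoxy)iodo]benzene, O=C(O[I](OC(=O)C(F)(F)F)c1ccccc1)C(F)(F)F
Why: The C4 carbonyl oxygen binds electrophilic divalent palladium (the trifluoroacetate formed in situ from Pd(OAc)2), and carboxylate-assisted concerted metalation–deprotonation of the peri C5–H bond gives a five-membered palladacycle (Pd, O, C4, C4a, C5). PhI(OCOCF3)2 oxidises it to an aryl trifluoroacetate complex of tetravalent palladium; C–O reductive elimination forms the C5–O bond of 14 and returns divalent palladium, and water then cleaves the aryl trifluoroacetate to phenol 15, which is held in a hydrogen bond to the C4 carbonyl. The closest known reaction type is the palladium-catalysed, ketone-directed ortho C–H hydroxylation of aryl ketones with hypervalent iodine oxidants, which also runs on cyclic aryl ketones. No ring is closed and no stereocentre is made; C2 and C3 only have to survive, and they should, because the medium holds no base that could enolise C3 or open ring C. The step needs site selectivity for C5 over nine other aryl C–H bonds, and the substrate secures it: the other carbon ortho to the carbonyl, C8a, carries O1, so C5–H is the only bond a carbonyl-bound metal can reach, and the acetate carbonyls are much weaker donors. It also needs chemoselectivity against direct oxidation of the arenes; the four acetates provide it by lowering the electron density of rings A and B and of the benzyl ring, and O5 stays masked as the trifluoroacetate until the oxidant is spent. The competing processes are dehydrogenation across C2–C3, which needs enolisation towards the acetoxy-bearing C3, and oxidation at the diarylmethane CH2; both are held back by a non-basic medium and an oxidant charge close to stoichiometric.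

Step 11
Reactants: 15 (2R,3R)-6-(4-acetoxybenzyl)-2-(4-acetoxyphenyl)-5-hydroxy-4-oxochroman-3,7-diyl diacetate
Product: 16 Gericudranin E, (2R,3R)-3,5,7-trihydroxy-6-(4-hydroxybenzyl)-2-(4-hydroxyphenyl)chroman-4-one
Conditions: 1.25 M HCl in MeOH, argon, 0 °C to rt
Reagents that add atoms: none
Why: Acid-catalysed transesterification removes the three aryl acetates and the C3 acetate, which the adjacent carbonyl activates, as methyl acetate. Acid is used and not base, because phenoxides and a C3 enolate would open ring C or let air oxidise the product to the flavonol.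

## Compound list

1 | 2,4,4′-trihydroxybenzophenone | O=C(c1ccc(O)cc1)c1ccc(O)cc1O | starting material
2 | 4-(4-hydroxybenzyl)benzene-1,3-diol | Oc1ccc(Cc2ccc(O)cc2O)cc1 | intermediate
3 | 1-[2,4-dihydroxy-5-(4-hydroxybenzyl)phenyl]ethan-1-one | CC(=O)c1cc(Cc2ccc(O)cc2)c(O)cc1O | intermediate
4 | 1-{4-(benzyloxy)-5-[4-(benzyloxy)benzyl]-2-hydroxyphenyl}ethan-1-one | CC(=O)c1cc(Cc2ccc(OCc3ccccc3)cc2)c(OCc2ccccc2)cc1O | intermediate
5 | (E)-1-{4-(benzyloxy)-5-[4-(benzyloxy)benzyl]-2-hydroxyphenyl}-3-(dimethylamino)prop-2-en-1-one | CN(C)/C=C/C(=O)c1cc(Cc2ccc(OCc3ccccc3)cc2)c(OCc2ccccc2)cc1O | intermediate (not isolated)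
6 | 7-(benzyloxy)-6-[4-(benzyloxy)benzyl]-4H-chromen-4-one | O=c1ccoc2cc(OCc3ccccc3)c(Cc3ccc(OCc4ccccc4)cc3)cc12 | intermediate
7 | 4-(benzyloxy)phenylboronic acid | OB(O)c1ccc(OCc2ccccc2)cc1 | starting material
8 | (2S)-7-(benzyloxy)-6-[4-(benzyloxy)benzyl]-2-[4-(benzyloxy)phenyl]chroman-4-one | O=C1c2c(cc(OCc3ccccc3)c(Cc3ccc(OCc4ccccc4)cc3)c2)O[C@H](c2ccc(OCc3ccccc3)cc2)C1 | intermediate
9 | (2S)-7-(benzyloxy)-6-[4-(benzyloxy)benzyl]-2-[4-(benzyloxy)phenyl]-4-(trimethylsilyloxy)-2H-chromene | C[Si](C)(C)OC1=C[C@@H](c2ccc(OCc3ccccc3)cc2)Oc2cc(OCc3ccccc3)c(Cc3ccc(OCc4ccccc4)cc3)cc21 | intermediate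
10 | (2R,3R)-7-(benzyloxy)-6-[4-(benzyloxy)benzyl]-2-[4-(benzyloxy)phenyl]-3-(trimethylsilyloxy)chroman-4-one | O=C1c2c(cc(OCc3ccccc3)c(Cc3ccc(OCc4ccccc4)cc3)c2)O[C@H](c2ccc(OCc3ccccc3)cc2)[C@H]1O[Si](C)(C)C | intermediate (not isolated)
11 | (2R,3R)-7-(benzyloxy)-6-[4-(benzyloxy)benzyl]-2-[4-(benzyloxy)phenyl]-3-hydroxychroman-4-one | O=C1c2c(cc(OCc3ccccc3)c(Cc3ccc(OCc4ccccc4)cc3)c2)O[C@H](c2ccc(OCc3ccccc3)cc2)[C@H]1O | intermediate
12 | (2R,3R)-3,7-dihydroxy-6-(4-hydroxybenzyl)-2-(4-hydroxyphenyl)chroman-4-one | O=C1c2c(cc(O)c(Cc3ccc(O)cc3)c2)O[C@H](c2ccc(O)cc2)[C@H]1O | intermediate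
13 | (2R,3R)-6-(4-acetoxybenzyl)-2-(4-acetoxyphenyl)-4-oxochroman-3,7-diyl diacetate | O=C1c2c(cc(OC(C)=O)c(Cc3ccc(OC(C)=O)cc3)c2)O[C@H](c2ccc(OC(C)=O)cc2)[C@H]1OC(C)=O | intermediate
14 | (2R,3R)-6-(4-acetoxybenzyl)-2-(4-acetoxyphenyl)-4-oxo-5-(trifluoroacetoxy)chroman-3,7-diyl diacetate | O=C1c2c(cc(OC(C)=O)c(Cc3ccc(OC(C)=O)cc3)c2OC(=O)C(F)(F)F)O[C@H](c2ccc(OC(C)=O)cc2)[C@H]1OC(C)=O | intermediate (not isolated)
15 | (2R,3R)-6-(4-acetoxybenzyl)-2-(4-acetoxyphenyl)-5-hydroxy-4-oxochroman-3,7-diyl diacetate | O=C1c2c(cc(OC(C)=O)c(Cc3ccc(OC(C)=O)cc3)c2O)O[C@H](c2ccc(OC(C)=O)cc2)[C@H]1OC(C)=O | intermediate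
16 | Gericudranin E, (2R,3R)-3,5,7-trihydroxy-6-(4-hydroxybenzyl)-2-(4-hydroxyphenyl)chroman-4-one | O=C1c2c(cc(O)c(Cc3ccc(O)cc3)c2O)O[C@H](c2ccc(O)cc2)[C@H]1O | target

## Step count and least certain steps

Total: 11 steps. Longest linear sequence: 11 steps, from 1 to 16; boronic acid 7 enters at step 5.

Step 10 (key step).
- Most likely failure: slow cyclopalladation. C5–H is flanked by the C6 benzyl group and the ring fusion, and the metal is held only by a weak carbonyl donor. Oxidant-driven background reactions can then take over: oxidation at the doubly benzylic CH2, dehydrogenation across C2–C3, or acetate-directed palladation at C8.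
- Fallback: replace the ketone by a stronger nitrogen director and use a milder oxidant. It sets out from 12 and comes back at 16.
- Route: 12 is condensed with hydroxylamine hydrochloride (pyridine, EtOH, 60 °C) to the oxime (2R,3S,4Z)-4-(hydroxyimino)-6-(4-hydroxybenzyl)-2-(4-hydroxyphenyl)chromane-3,7-diol F1. The 3S descriptor reflects only the changed ranking at C4; the spatial arrangement is that of 12. Ac2O in pyridine gives (2R,3S,4Z)-4-(acetoxyimino)-6-(4-acetoxybenzyl)-2-(4-acetoxyphenyl)chromane-3,7-diyl diacetate F2. Its O-acetyl oxime nitrogen points at C5–H and is a far better donor than the ketone oxygen. Oxime-directed C–H acetoxylation (Pd(OAc)2 5 mol %, PhI(OAc)2, AcOH/Ac2O, 90 °C), a known reaction of O-acetyl oximes, should give (2R,3S,4Z)-4-(acetoxyimino)-6-(4-acetoxybenzyl)-2-(4-acetoxyphenyl)chromane-3,5,7-triyl triacetate F3. Aqueous NaHSO3 in EtOH at 60 °C returns the ketone (2R,3R)-6-(4-acetoxybenzyl)-2-(4-acetoxyphenyl)-4-oxochroman-3,5,7-triyl triacetate F4, and the conditions of step 11 convert F4 into 16.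

Step 5.
- Most likely failure: protodeboronation of the electron-rich boronic acid outruns insertion into a chromone that the C7 alkoxy group makes less electrophilic, or facial discrimination is incomplete.
- Fallback: build ring C from a chalcone epoxide, so that the stereocentres come from an asymmetric epoxidation. It sets out from 4 and comes back at 11.
- Route: Claisen–Schmidt condensation of 4 with 4-(benzyloxy)benzaldehyde (KOH, EtOH, rt) gives (E)-1-{4-(benzyloxy)-5-[4-(benzyloxy)benzyl]-2-hydroxyphenyl}-3-[4-(benzyloxy)phenyl]prop-2-en-1-one F5. The chelated hydroxyl is protected (NaH, MeOCH2Cl, DMF, 0 °C) to give (E)-1-{4-(benzyloxy)-5-[4-(benzyloxy)benzyl]-2-(methoxymethoxy)phenyl}-3-[4-(benzyloxy)phenyl]prop-2-en-1-one F6. Juliá–Colonna epoxidation (poly-L-leucine, urea–H2O2, DBU, THF) should give {4-(benzyloxy)-5-[4-(benzyloxy)benzyl]-2-(methoxymethoxy)phenyl}{(2R,3S)-3-[4-(benzyloxy)phenyl]oxiran-2-yl}methanone F7. HCl in MeOH at 45 °C removes the methoxymethyl group, and the freed phenol opens the epoxide at the benzylic carbon with inversion (6-endo) to give 11.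

Step 7.
- Most likely failure: the carboxylic acid formed from the peracid protodesilylates the enol ether before oxygen transfer, which returns 8. Forcing the reaction with more peracid invites Baeyer–Villiger oxidation.
- Fallback: osmium-catalysed dihydroxylation of the enol ether (OsO4 2 mol %, N-methylmorpholine N-oxide, acetone/H2O, 0 °C). It sets out from 9 and comes back at 11. Osmylation anti to the C2 aryl group and collapse of the silylated hemiketal give 11 in a neutral medium. No new compound is made (F0).

Step 11.
- Most likely failure: solvolysis of the secondary C3 acetate is slow under acid mild enough for the product. Forcing it lets ring C open at C2–O1 with help from the free 4′-hydroxyl, and C2 epimerises.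
- Fallback: change the protecting group so that the last step is a neutral hydrogenolysis. It sets out from 12 and comes back at 16.
- Route: benzyl chloroformate and pyridine in CH2Cl2 at 0 °C give (2R,3R)-3,7-bis{[(benzyloxy)carbonyl]oxy}-6-(4-{[(benzyloxy)carbonyl]oxy}benzyl)-2-(4-{[(benzyloxy)carbonyl]oxy}phenyl)chroman-4-one F8, whose carbonates deactivate the arenes as the acetates do. The conditions of step 10 should give (2R,3R)-3,7-bis{[(benzyloxy)carbonyl]oxy}-6-(4-{[(benzyloxy)carbonyl]oxy}benzyl)-5-hydroxy-2-(4-{[(benzyloxy)carbonyl]oxy}phenyl)chroman-4-one F9. H2 over Pd/C in EtOAc at rt removes the four carbonates and gives 16.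

## Further compounds

F1 | step 10 | (2R,3S,4Z)-4-(hydroxyimino)-6-(4-hydroxybenzyl)-2-(4-hydroxyphenyl)chromane-3,7-diol | O/N=C1/c2c(cc(O)c(Cc3ccc(O)cc3)c2)O[C@H](c2ccc(O)cc2)[C@H]1O
F2 | step 10 | (2R,3S,4Z)-4-(acetoxyimino)-6-(4-acetoxybenzyl)-2-(4-acetoxyphenyl)chromane-3,7-diyl diacetate | CC(=O)O/N=C1/c2c(cc(OC(C)=O)c(Cc3ccc(OC(C)=O)cc3)c2)O[C@H](c2ccc(OC(C)=O)cc2)[C@H]1OC(C)=O
F3 | step 10 | (2R,3S,4Z)-4-(acetoxyimino)-6-(4-acetoxybenzyl)-2-(4-acetoxyphenyl)chromane-3,5,7-triyl triacetate | CC(=O)O/N=C1/c2c(cc(OC(C)=O)c(Cc3ccc(OC(C)=O)cc3)c2OC(C)=O)O[C@H](c2ccc(OC(C)=O)cc2)[C@H]1OC(C)=O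
F4 | step 10 | (2R,3R)-6-(4-acetoxybenzyl)-2-(4-acetoxyphenyl)-4-oxochroman-3,5,7-triyl triacetate | O=C1c2c(cc(OC(C)=O)c(Cc3ccc(OC(C)=O)cc3)c2OC(C)=O)O[C@H](c2ccc(OC(C)=O)cc2)[C@H]1OC(C)=O
F5 | step 5 | (E)-1-{4-(benzyloxy)-5-[4-(benzyloxy)benzyl]-2-hydroxyphenyl}-3-[4-(benzyloxy)phenyl]prop-2-en-1-one | O=C(/C=C/c1ccc(OCc2ccccc2)cc1)c1cc(Cc2ccc(OCc3ccccc3)cc2)c(OCc2ccccc2)cc1O
F6 | step 5 | (E)-1-{4-(benzyloxy)-5-[4-(benzyloxy)benzyl]-2-(methoxymethoxy)phenyl}-3-[4-(benzyloxy)phenyl]prop-2-en-1-one | O=C(/C=C/c1ccc(OCc2ccccc2)cc1)c1cc(Cc2ccc(OCc3ccccc3)cc2)c(OCc2ccccc2)cc1OCOC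
F7 | step 5 | {4-(benzyloxy)-5-[4-(benzyloxy)benzyl]-2-(methoxymethoxy)phenyl}{(2R,3S)-3-[4-(benzyloxy)phenyl]oxiran-2-yl}methanone | O=C([C@@H]1O[C@H]1c1ccc(OCc2ccccc2)cc1)c1cc(Cc2ccc(OCc3ccccc3)cc2)c(OCc2ccccc2)cc1OCOC
F0 | step 7 | none | none
F8 | step 11 | (2R,3R)-3,7-bis{[(benzyloxy)carbonyl]oxy}-6-(4-{[(benzyloxy)carbonyl]oxy}benzyl)-2-(4-{[(benzyloxy)carbonyl]oxy}phenyl)chroman-4-one | O=C1c2c(cc(OC(=O)OCc3ccccc3)c(Cc3ccc(OC(=O)OCc4ccccc4)cc3)c2)O[C@H](c2ccc(OC(=O)OCc3ccccc3)cc2)[C@H]1OC(=O)OCc1ccccc1
F9 | step 11 | (2R,3R)-3,7-bis{[(benzyloxy)carbonyl]oxy}-6-(4-{[(benzyloxy)carbonyl]oxy}benzyl)-5-hydroxy-2-(4-{[(benzyloxy)carbonyl]oxy}phenyl)chroman-4-one | O=C1c2c(cc(OC(=O)OCc3ccccc3)c(Cc3ccc(OC(=O)OCc4ccccc4)cc3)c2O)O[C@H](c2ccc(OC(=O)OCc3ccccc3)cc2)[C@H]1OC(=O)OCc1ccccc1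
A1 | alternative 1 | (2R,3R)-5,7-bis(benzyloxy)-6-[4-(benzyloxy)benzyl]-2-[4-(benzyloxy)phenyl]-3-hydroxychroman-4-one | O=C1c2c(cc(OCc3ccccc3)c(Cc3ccc(OCc4ccccc4)cc3)c2OCc2ccccc2)O[C@H](c2ccc(OCc3ccccc3)cc2)[C@H]1O
A2 | alternative 2 | (2S)-5,7-bis(benzyloxy)-6-[4-(benzyloxy)benzyl]-2-[4-(benzyloxy)phenyl]chroman-4-one | O=C1c2c(cc(OCc3ccccc3)c(Cc3ccc(OCc4ccccc4)cc3)c2OCc2ccccc2)O[C@H](c2ccc(OCc3ccccc3)cc2)C1
A3 | alternative 3 | (2R,3R)-7-(benzyloxy)-2-[4-(benzyloxy)phenyl]-6-{[4-(benzyloxy)phenyl](phenylthio)methyl}-3-(tert-butyldimethylsilyloxy)-5-hydroxychroman-4-one (both epimers at the thioether carbon) | O=C1c2c(cc(OCc3ccccc3)c(C(Sc3ccccc3)c3ccc(OCc4ccccc4)cc3)c2O)O[C@H](c2ccc(OCc3ccccc3)cc2)[C@H]1O[Si](C)(C)C(C)(C)C
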